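The tetrahydrofuran is opened at O1–C2. A twofold axis runs through O1 and the midpoint of C3–C4, so C2 and C5 are equivalent and both benzylic C–O bonds can be made by SN2 inversion from one all-(R) 1,4-diol, held as a seven-membered cyclic sulfate. Acetate opens it at C5; methanolysis frees the alkoxide, which closes the ring on the C2 sulfate. This double inversion sets both benzylic centres and gives the contra-thermodynamic 2,3-cis-3,4-trans-4,5-cis core in one operation; aryl tosylates suppress benzylic ionization. The sulfate comes from auxiliary-controlled enolate homocoupling and CBS reduction; the side chains follow by lactate-derived SN2 etherification and Felkin–Anh reduction.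

Key step: step 7

Remark: the tetrahydrofuran is numbered O1, C2–C5; in each side chain C7 is the carbinol carbon and C8 the aryloxy-bearing carbon. The route assumes that 3-methoxy-4-(tosyloxy)phenyl groups are too electron-poor to ionize at the benzylic position, which is the reason the phenols are carried as tosylates.

Step 1
Reactants: 1 (S)-4-benzyl-3-propionyloxazolidin-2-one (two molecules)
Product: 2 (2R,3R)-1,4-bis[(S)-4-benzyl-2-oxooxazolidin-3-yl]-2,3-dimethylbutane-1,4-dione
Conditions: LiN(i-Pr)2, THF, −78 °C; then TiCl4, −78 °C to rt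
Reagents that add atoms: none
Why: Oxidative enolate homocoupling of the chelated Z-lithium enolate with tetravalent titanium as one-electron oxidant; each α-carbon should bond on the face opposite the benzyl group, as in an Evans alkylation, which gives the (2R,3R) dimer.

Step 2
Reactants: 2 (2R,3R)-bis-imide
Product: 3 (2R,3R)-N1,N4-dimethoxy-N1,N4,2,3-tetramethylbutanediamide
Conditions: MeNH(OMe)·HCl, AlMe3, CH2Cl2, 0 °C to rt
Reagents that add atoms: N,O-dimethylhydroxylamine hydrochloride CNOC.Cl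
Why: Aluminium-amide transamidation (Weinreb amide formation) cleaves the exocyclic imide C–N bonds without base, so the two α-stereocentres should be untouched.

Step 3
Reactants: 4 4-bromo-2-methoxyphenol
Product: 5 4-bromo-2-methoxyphenyl 4-methylbenzenesulfonate
Conditions: TsCl, Et3N, DMAP (cat.), CH2Cl2, 0 °C to rt
Reagents that add atoms: 4-toluenesulfonyl chloride Cc1ccc(S(=O)(=O)Cl)cc1
Why: Phenol O-sulfonylation; the tosylate protects the phenol and later makes the aryl ring electron-poor.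

Step 4
Reactants: 5 4-bromo-2-methoxyphenyl 4-methylbenzenesulfonate (2.6 equiv), 3 (2R,3R)-bis-Weinreb amide
Product: 7 (2R,3R)-1,4-bis[3-methoxy-4-(tosyloxy)phenyl]-2,3-dimethylbutane-1,4-dione, via arylmagnesium bromide 6 (not isolated)
Conditions: Mg turnings, LiCl, THF, 0 °C to rt; then 3, −20 °C to rt; aq. NH4Cl
Reagents that add atoms: none
Why: LiCl-assisted magnesium insertion tolerates the aryl sulfonate, and the Weinreb ketone synthesis proceeds through chelated tetrahedral intermediates that prevent over-addition and enolization, so the (2R,3R) centres should persist.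

Step 5
Reactants: 7 (2R,3R)-diketone
Product: 8 (1R,2R,3R,4R)-1,4-bis[3-methoxy-4-(tosyloxy)phenyl]-2,3-dimethylbutane-1,4-diol
Conditions: 2-methyl-CBS-oxazaborolidine (0.4 equiv, enantiomer chosen for the 1R,4R configuration), BH3·SMe2, THF, −20 °C; MeOH quench
Reagents that add atoms: none
Why: Corey–Bakshi–Shibata reduction; the catalyst delivers hydride to the Si face of each aryl ketone to give (R)-carbinols, the same sense as Felkin–Anh control by the neighbouring (R)-methyl centre (matched case), so the twofold-symmetric anti,anti-diol should result.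

Step 6
Reactants: 8 (1R,2R,3R,4R)-diol
Product: 10 (4R,5R,6R,7R)-4,7-bis[3-methoxy-4-(tosyloxy)phenyl]-5,6-dimethyl-1,3,2-dioxathiepane 2,2-dioxide, via cyclic sulfite 9 (not isolated)
Conditions: SOCl2, Et3N, CH2Cl2, −20 to 0 °C; then RuCl3 (1 mol%), NaIO4, MeCN/H2O, 0 °C
Reagents that add atoms: thionyl chloride O=S(Cl)Cl; sodium periodate [Na+].[O-]I(=O)(=O)=O
Why: Two-stage cyclic sulfate synthesis (sulfite formation, then RuO4-catalysed oxidation at sulfur) touches no C–O bond, so all four centres are retained, and the electron-poor aryl groups should keep the benzylic sulfate from ionizing.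

Step 7
Reactants: 10 (4R,5R,6R,7R)-cyclic sulfate
Product: 13 (2S,3R,4R,5S)-2,5-bis[3-methoxy-4-(tosyloxy)phenyl]-3,4-dimethyltetrahydrofuran, via acetoxy sulfate 11 (not isolated), via hydroxy sulfate 12 (not isolated)
Conditions: Bu4NOAc, DMF, 40 °C; then K2CO3, MeOH, 40 °C
Reagents that add atoms: tetrabutylammonium acetate CC(=O)[O-].CCCC[N+](CCCC)(CCCC)CCCC
Why: Acetate attacks one benzylic carbon of the cyclic sulfate by SN2 with inversion (the twofold axis makes the two carbons equivalent, so either attack gives the same acetoxy sulfate 11); methanolysis of the acetate then frees the C5 alkoxide of 12, which displaces the remaining sulfate monoester at C2 with a second inversion and so forms the O1–C2 bond. The closest known reaction type is the double nucleophilic displacement of 1,4-diol cyclic sulfates used for twofold-symmetric phospholanes, thiolanes and pyrrolidines, combined with carboxylate opening of cyclic sulfates. The tetrahydrofuran closes by a 5-exo-tet intramolecular Williamson etherification. C5 is set by the stereospecific inversion in the acetate opening and C2 by the stereospecific inversion in the ring closure, so the all-(R) diol is translated into the (2S,5S) ether in which each aryl group is cis to its neighbouring methyl group, the arrangement that cationic closures do not favour. The step needs substitution at carbon to win over benzylic ionization, elimination and attack at sulfur: the para-tosyloxy and meta-methoxy substituents make the benzylic carbons poor cation sites, acetate is a weak base, and the sulfate monoanion formed after the first opening resists a second intermolecular attack yet remains a competent leaving group for the intramolecular closure.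

Step 8
Reactants: 13 (2S,3R,4R,5S)-bis(aryl tosylate)
Product: 14 (2S,3R,4R,5S)-2,5-bis(4-hydroxy-3-methoxyphenyl)-3,4-dimethyltetrahydrofuran
Conditions: Mg, MeOH, rt; aq. NH4Cl
Reagents that add atoms: none
Why: Single-electron reductive S–O cleavage of the aryl sulfonates frees both phenols under non-acidic conditions, so the acid-labile 2,3-cis and 4,5-cis benzylic ether centres should not epimerize.

Step 9
Reactants: 15 (S)-2-hydroxy-N,N-dimethylpropanamide, 16 (3,4-dimethoxyphenyl)magnesium bromide (2.5 equiv)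
Product: 17 (S)-1-(3,4-dimethoxyphenyl)-2-hydroxypropan-1-one
Conditions: THF, −20 °C to rt; aq. NH4Cl
Reagents that add atoms: none
Why: Grignard addition to the tertiary amide, in which the magnesium alkoxide of the α-hydroxyl chelates the tetrahedral intermediate so the ketone is released only on work-up and the lactate stereocentre is not involved.

Step 10
Reactants: 17 (S)-α-hydroxy ketone
Product: 18 (S)-1-(3,4-dimethoxyphenyl)-1-oxopropan-2-yl 4-methylbenzenesulfonate
Conditions: TsCl, pyridine, CH2Cl2, 0 °C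
Reagents that add atoms: 4-toluenesulfonyl chloride Cc1ccc(S(=O)(=O)Cl)cc1
Why: O-sulfonylation leaves the C–O bond intact, so the (S) configuration is retained, and the weak base limits enolization.

Step 11
Reactants: 14 bisphenol, 18 (S)-α-tosyloxy ketone (2.2 equiv)
Product: 19 (2R,2'R)-2,2'-{[(2S,3R,4R,5S)-3,4-dimethyltetrahydrofuran-2,5-diyl]bis[(2-methoxy-4,1-phenylene)oxy]}bis[1-(3,4-dimethoxyphenyl)propan-1-one]
Conditions: BEMP (2-tert-butylimino-2-diethylamino-1,3-dimethylperhydro-1,3,2-diazaphosphorine, 2.1 equiv), MeCN, 0 °C to rt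
Reagents that add atoms: none
Why: Double Williamson etherification by SN2 at the α-keto sulfonate inverts each C8 from (S) to (R), and the non-nucleophilic tosylate leaving group cannot racemize the electrophile by re-addition.

Step 12
Reactants: 19 bis(α-aryloxy ketone)
Product: 20 manassantin A
Conditions: polymer-supported borohydride (quaternary ammonium resin, BH4 form), MeOH, 0 °C to rt
Reagents that add atoms: none
Why: Felkin–Anh reduction with a non-chelating ammonium counter-ion places hydride anti to the C8 aryloxy group, which should give the threo (7R,8R) carbinol in both side chains.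

Compound list
1 | (S)-4-benzyl-3-propionyloxazolidin-2-one | CCC(=O)N1[C@@H](Cc2ccccc2)COC1=O | starting material
2 | (2R,3R)-1,4-bis[(S)-4-benzyl-2-oxooxazolidin-3-yl]-2,3-dimethylbutane-1,4-dione | O=C([C@H](C)[C@@H](C)C(=O)N1[C@@H](Cc2ccccc2)COC1=O)N1[C@@H](Cc3ccccc3)COC1=O | intermediate
3 | (2R,3R)-N1,N4-dimethoxy-N1,N4,2,3-tetramethylbutanediamide | CON(C)C(=O)[C@H](C)[C@@H](C)C(=O)N(C)OC | intermediate
4 | 4-bromo-2-methoxyphenol | COc1cc(Br)ccc1O | starting material
5 | 4-bromo-2-methoxyphenyl 4-methylbenzenesulfonate | COc1cc(Br)ccc1OS(=O)(=O)c1ccc(C)cc1 | intermediate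
6 | [3-methoxy-4-(tosyloxy)phenyl]magnesium bromide (LiCl complex) | COc1cc([Mg]Br)ccc1OS(=O)(=O)c1ccc(C)cc1 | intermediate
7 | (2R,3R)-1,4-bis[3-methoxy-4-(tosyloxy)phenyl]-2,3-dimethylbutane-1,4-dione | COc1cc(C(=O)[C@H](C)[C@@H](C)C(=O)c2ccc(OS(=O)(=O)c3ccc(C)cc3)c(OC)c2)ccc1OS(=O)(=O)c1ccc(C)cc1 | intermediate
8 | (1R,2R,3R,4R)-1,4-bis[3-methoxy-4-(tosyloxy)phenyl]-2,3-dimethylbutane-1,4-diol | COc1cc([C@H](O)[C@H](C)[C@@H](C)[C@@H](O)c2ccc(OS(=O)(=O)c3ccc(C)cc3)c(OC)c2)ccc1OS(=O)(=O)c1ccc(C)cc1 | intermediate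
9 | (4R,5R,6R,7R)-4,7-bis[3-methoxy-4-(tosyloxy)phenyl]-5,6-dimethyl-1,3,2-dioxathiepane 2-oxide | COc1cc([C@@H]2OS(=O)O[C@@H](c3ccc(OS(=O)(=O)c4ccc(C)cc4)c(OC)c3)[C@H](C)[C@H]2C)ccc1OS(=O)(=O)c1ccc(C)cc1 | intermediate
10 | (4R,5R,6R,7R)-4,7-bis[3-methoxy-4-(tosyloxy)phenyl]-5,6-dimethyl-1,3,2-dioxathiepane 2,2-dioxide | COc1cc([C@@H]2OS(=O)(=O)O[C@@H](c3ccc(OS(=O)(=O)c4ccc(C)cc4)c(OC)c3)[C@H](C)[C@H]2C)ccc1OS(=O)(=O)c1ccc(C)cc1 | intermediate
11 | tetrabutylammonium (1R,2R,3R,4S)-4-acetoxy-1,4-bis[3-methoxy-4-(tosyloxy)phenyl]-2,3-dimethylbutyl sulfate | COc1cc([C@@H](OC(C)=O)[C@H](C)[C@@H](C)[C@@H](OS(=O)(=O)[O-])c2ccc(OS(=O)(=O)c3ccc(C)cc3)c(OC)c2)ccc1OS(=O)(=O)c1ccc(C)cc1.CCCC[N+](CCCC)(CCCC)CCCC | intermediate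
12 | tetrabutylammonium (1R,2R,3R,4S)-4-hydroxy-1,4-bis[3-methoxy-4-(tosyloxy)phenyl]-2,3-dimethylbutyl sulfate (reacts as its potassium alkoxide) | COc1cc([C@@H](O)[C@H](C)[C@@H](C)[C@@H](OS(=O)(=O)[O-])c2ccc(OS(=O)(=O)c3ccc(C)cc3)c(OC)c2)ccc1OS(=O)(=O)c1ccc(C)cc1.CCCC[N+](CCCC)(CCCC)CCCC | intermediate
13 | (2S,3R,4R,5S)-2,5-bis[3-methoxy-4-(tosyloxy)phenyl]-3,4-dimethyltetrahydrofuran | COc1cc([C@H]2O[C@H](c3ccc(OS(=O)(=O)c4ccc(C)cc4)c(OC)c3)[C@H](C)[C@H]2C)ccc1OS(=O)(=O)c1ccc(C)cc1 | intermediate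
14 | (2S,3R,4R,5S)-2,5-bis(4-hydroxy-3-methoxyphenyl)-3,4-dimethyltetrahydrofuran | COc1cc([C@H]2O[C@H](c3ccc(O)c(OC)c3)[C@H](C)[C@H]2C)ccc1O | intermediate
15 | (S)-2-hydroxy-N,N-dimethylpropanamide | C[C@H](O)C(=O)N(C)C | starting material
16 | (3,4-dimethoxyphenyl)magnesium bromide (THF solution) | COc1ccc([Mg]Br)cc1OC | starting material
17 | (S)-1-(3,4-dimethoxyphenyl)-2-hydroxypropan-1-one | C[C@H](O)C(=O)c1ccc(OC)c(OC)c1 | intermediate
18 | (S)-1-(3,4-dimethoxyphenyl)-1-oxopropan-2-yl 4-methylbenzenesulfonate | C[C@H](OS(=O)(=O)c1ccc(C)cc1)C(=O)c1ccc(OC)c(OC)c1 | intermediate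
19 | (2R,2'R)-2,2'-{[(2S,3R,4R,5S)-3,4-dimethyltetrahydrofuran-2,5-diyl]bis[(2-methoxy-4,1-phenylene)oxy]}bis[1-(3,4-dimethoxyphenyl)propan-1-one] | COc1ccc(C(=O)[C@@H](C)Oc2ccc([C@H]3O[C@H](c4ccc(O[C@H](C)C(=O)c5ccc(OC)c(OC)c5)c(OC)c4)[C@H](C)[C@H]3C)cc2OC)cc1OC | intermediate
20 | manassantin A | COc1ccc([C@@H](O)[C@@H](C)Oc2ccc([C@H]3O[C@H](c4ccc(O[C@H](C)[C@H](O)c5ccc(OC)c(OC)c5)c(OC)c4)[C@H](C)[C@H]3C)cc2OC)cc1OC | target

Total step count: 12 steps. Longest linear sequence: 9 steps (steps 1, 2, 4, 5, 6, 7, 8, 11, 12).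

Steps most likely to fail

Step 7. Acetate may act as a base and eliminate to a styrene, or attack at sulfur instead of the hindered benzylic carbon. The closure on the sulfate monoanion may also be slow enough for hydrolysis with retention to compete. The fallback sets out from diol 8 and comes back at 13, replacing the tethered bis-electrophile by a stepwise double inversion. Because the two hydroxyls of 8 are equivalent, one equivalent of TBSCl with imidazole should give a single mono-silyl ether, (1R,2R,3R,4R)-4-[(tert-butyldimethylsilyl)oxy]-1,4-bis[3-methoxy-4-(tosyloxy)phenyl]-2,3-dimethylbutan-1-ol F1. A Mitsunobu reaction (4-nitrobenzoic acid, PPh3, DIAD) inverts the free carbinol to the (1S)-4-nitrobenzoate F2. HF·pyridine removes the silyl group to give the hydroxy ester F3, and MsCl/Et3N converts it into the mesylate F4. K2CO3 in MeOH then cleaves the ester, and the alkoxide closes onto the benzylic mesylate with inversion to give 13.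

Step 6. Chlorosulfite collapse to a benzylic chloride or premature cyclodehydration may occur during sulfite formation, and RuO4 may oxidatively degrade the methoxy-substituted rings. The fallback sets out from 8 and comes back at 13 without any cyclic sulfur ester. MsCl/Et3N at −20 °C gives the (1R,2R,3R,4R)-1,4-diyl dimethanesulfonate F5. One equivalent of Bu4NOAc in DMF then performs a statistical mono-substitution with inversion to the (1S)-acetoxy mesylate F6, with unreacted F5 recycled. K2CO3 in MeOH unmasks the alkoxide, which closes on the remaining mesylate with inversion to give 13.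

Step 11. Enolization of the α-sulfonyloxy ketone or of the α-aryloxy ketone product under base may epimerize C8, and the second alkylation may stall. The fallback sets out from 14 and comes back at 19, setting C8 under neutral conditions. A double Mitsunobu etherification of 14 with (S)-2-hydroxy-N,N-dimethylpropanamide 15 (PPh3, DIAD, THF) inverts the lactate centre and gives the bis[(R)-2-aryloxy-N,N-dimethylpropanamide] F7. Addition of (3,4-dimethoxyphenyl)magnesium bromide 16 to both amides releases diketone 19 only on aqueous work-up.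

Further compounds
F1 | step 7 | (1R,2R,3R,4R)-4-[(tert-butyldimethylsilyl)oxy]-1,4-bis[3-methoxy-4-(tosyloxy)phenyl]-2,3-dimethylbutan-1-ol | COc1cc([C@H](O)[C@H](C)[C@@H](C)[C@@H](O[Si](C)(C)C(C)(C)C)c2ccc(OS(=O)(=O)c3ccc(C)cc3)c(OC)c2)ccc1OS(=O)(=O)c1ccc(C)cc1
F2 | step 7 | (1S,2R,3R,4R)-4-[(tert-butyldimethylsilyl)oxy]-1,4-bis[3-methoxy-4-(tosyloxy)phenyl]-2,3-dimethylbutyl 4-nitrobenzoate | COc1cc([C@@H](OC(=O)c2ccc(cc2)[N+](=O)[O-])[C@H](C)[C@@H](C)[C@@H](O[Si](C)(C)C(C)(C)C)c2ccc(OS(=O)(=O)c3ccc(C)cc3)c(OC)c2)ccc1OS(=O)(=O)c1ccc(C)cc1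
F3 | step 7 | (1S,2R,3R,4R)-4-hydroxy-1,4-bis[3-methoxy-4-(tosyloxy)phenyl]-2,3-dimethylbutyl 4-nitrobenzoate | COc1cc([C@@H](OC(=O)c2ccc(cc2)[N+](=O)[O-])[C@H](C)[C@@H](C)[C@@H](O)c2ccc(OS(=O)(=O)c3ccc(C)cc3)c(OC)c2)ccc1OS(=O)(=O)c1ccc(C)cc1
F4 | step 7 | (1S,2R,3R,4R)-4-(methylsulfonyloxy)-1,4-bis[3-methoxy-4-(tosyloxy)phenyl]-2,3-dimethylbutyl 4-nitrobenzoate | COc1cc([C@@H](OC(=O)c2ccc(cc2)[N+](=O)[O-])[C@H](C)[C@@H](C)[C@@H](OS(C)(=O)=O)c2ccc(OS(=O)(=O)c3ccc(C)cc3)c(OC)c2)ccc1OS(=O)(=O)c1ccc(C)cc1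
F5 | step 6 | (1R,2R,3R,4R)-1,4-bis[3-methoxy-4-(tosyloxy)phenyl]-2,3-dimethylbutane-1,4-diyl dimethanesulfonate | COc1cc([C@H](OS(C)(=O)=O)[C@H](C)[C@@H](C)[C@@H](OS(C)(=O)=O)c2ccc(OS(=O)(=O)c3ccc(C)cc3)c(OC)c2)ccc1OS(=O)(=O)c1ccc(C)cc1
F6 | step 6 | (1S,2R,3R,4R)-4-(methylsulfonyloxy)-1,4-bis[3-methoxy-4-(tosyloxy)phenyl]-2,3-dimethylbutyl acetate | COc1cc([C@@H](OC(C)=O)[C@H](C)[C@@H](C)[C@@H](OS(C)(=O)=O)c2ccc(OS(=O)(=O)c3ccc(C)cc3)c(OC)c2)ccc1OS(=O)(=O)c1ccc(C)cc1
F7 | step 11 | (2R,2'R)-2,2'-{[(2S,3R,4R,5S)-3,4-dimethyltetrahydrofuran-2,5-diyl]bis[(2-methoxy-4,1-phenylene)oxy]}bis(N,N-dimethylpropanamide) | CN(C)C(=O)[C@@H](C)Oc1ccc([C@H]2O[C@H](c3ccc(O[C@H](C)C(=O)N(C)C)c(OC)c3)[C@H](C)[C@H]2C)cc1OC
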